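**Plan**
- The last disconnections are the three O–benzyl bonds and the saturation of the A–B bridge, which is unmasked as a diarylalkyne.
- Both aryl–C(sp) bonds of that alkyne are cut together, giving 3-iodoanisole, trimethylsilylacetylene and a ring B aryl bromide. This is possible because the bridge is a bare CH2–CH2 unit between C1 of the 3-methoxyphenyl ring A and C1 of the 4-hydroxy-3-aryloxyphenyl ring B, i.e. a reduced acetylene.
- The C–D ethylene bridge is cut at its central C–C bond (olefination, then C=C reduction), and the B–O–C diaryl ether at the O–C(ring C) bond (SNAr).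
- Forward: ring B phenol from 5-bromosalicylaldehyde; diaryl ether with 4-fluorobenzaldehyde (ring C); ring D by Horner–Wadsworth–Emmons olefination and diimide reduction; rings A and B joined through acetylene; global hydrogenation.
- Stereochemistry: the target has no stereocentre. The only stereo element on the way, the E-alkene of the olefination, is erased by reduction.

Key step: step 10

Remark: the target is achiral (no stereocentre, no stereogenic double bond), so "single enantiomer" is read as the one compound drawn and no stereocontrol is needed.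

**Route**

Step 1
Reactants: 1 5-bromosalicylaldehyde
Product: 2 2-(benzyloxy)-5-bromobenzaldehyde
Conditions: BnBr, K2CO3, DMF, rt
Reagents that add atoms: benzyl bromide, BrCc1ccccc1
Why: Williamson ether synthesis, in which the phenoxide of 1 displaces bromide from the benzylic halide and the aldehyde and aryl bromide are inert.

Step 2
Reactants: 2 2-(benzyloxy)-5-bromobenzaldehyde
Product: 4 2-(benzyloxy)-5-bromophenol, via aryl formate 3 (not isolated)
Conditions: mCPBA, CH2Cl2, 0 °C to rt; aq. NaHCO3/Na2S2O3 wash; then K2CO3 (cat.), MeOH, rt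
Reagents that add atoms: mCPBA, OOC(=O)c1cccc(Cl)c1
Why: Baeyer–Villiger (Dakin-type) oxidation, in which the aryl group carrying the ortho-benzyloxy donor migrates in preference to hydride to give formate 3, which base-catalysed methanolysis converts into the phenol without touching the benzyl ether or the C–Br bond.

Step 3
Reactants: 4 2-(benzyloxy)-5-bromophenol, 5 4-fluorobenzaldehyde
Product: 6 4-[2-(benzyloxy)-5-bromophenoxy]benzaldehyde
Conditions: K2CO3, DMF, 130 °C
Reagents that add atoms: none
Why: Nucleophilic aromatic substitution (addition–elimination), in which the para-formyl group activates the C–F bond towards the phenoxide while the unactivated C–Br bond of ring B is left alone.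

Step 4
Reactants: 7 2,5-dihydroxybenzaldehyde
Product: 8 2,5-bis(benzyloxy)benzaldehyde
Conditions: BnBr (2.5 equiv), K2CO3, DMF, 60 °C, under argon
Reagents that add atoms: benzyl bromide, BrCc1ccccc1
Why: Double Williamson etherification, with gentle heating to alkylate the hydrogen-bonded 2-OH and exclusion of air to protect the hydroquinone dianion from oxidation.

Step 5
Reactants: 8 2,5-bis(benzyloxy)benzaldehyde
Product: 9 [2,5-bis(benzyloxy)phenyl]methanol
Conditions: NaBH4, MeOH/THF, 0 °C
Reagents that add atoms: none
Why: Borohydride reduction of an aryl aldehyde to the benzylic alcohol, to which benzyl ethers are inert.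

Step 6
Reactants: 9 [2,5-bis(benzyloxy)phenyl]methanol
Product: 10 1,4-bis(benzyloxy)-2-(bromomethyl)benzene
Conditions: PBr3, CH2Cl2, 0 °C
Reagents that add atoms: phosphorus tribromide, BrP(Br)Br
Why: Bromination of a benzylic alcohol through its phosphite ester (SN2 by bromide), fast at 0 °C for this electron-rich benzylic position; the bromide should be used directly.

Step 7
Reactants: 10 1,4-bis(benzyloxy)-2-(bromomethyl)benzene
Product: 11 diethyl {[2,5-bis(benzyloxy)phenyl]methyl}phosphonate
Conditions: P(OEt)3 (neat), 130 °C
Reagents that add atoms: triethyl phosphite, CCOP(OCC)OCC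
Why: Michaelis–Arbuzov reaction, in which the phosphite attacks the benzylic bromide and the phosphonium intermediate loses bromoethane, which distils out.

Step 8
Reactants: 6 4-[2-(benzyloxy)-5-bromophenoxy]benzaldehyde, 11 diethyl {[2,5-bis(benzyloxy)phenyl]methyl}phosphonate
Product: 12 1-(benzyloxy)-4-bromo-2-(4-{(E)-2-[2,5-bis(benzyloxy)phenyl]ethenyl}phenoxy)benzene
Conditions: KOtBu, THF, 0 °C to rt (anion of 11 formed first, then 6 added)
Reagents that add atoms: none
Why: Horner–Wadsworth–Emmons olefination of a non-enolisable aryl aldehyde with a benzylic phosphonate anion, which gives the E-stilbene under thermodynamic control of the reversible addition step.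

Step 9
Reactants: 12 1-(benzyloxy)-4-bromo-2-(4-{(E)-2-[2,5-bis(benzyloxy)phenyl]ethenyl}phenoxy)benzene
Product: 13 1-(benzyloxy)-4-bromo-2-(4-{2-[2,5-bis(benzyloxy)phenyl]ethyl}phenoxy)benzene
Conditions: TsNHNH2 (excess, in portions), NaOAc, DME/H2O, reflux
Reagents that add atoms: none
Why: Diimide reduction, a concerted syn transfer of H2 to the non-polar C=C bond that, unlike catalytic hydrogenation, leaves the aryl bromide and the three benzyl ethers intact.

Step 10
Reactants: 13 1-(benzyloxy)-4-bromo-2-(4-{2-[2,5-bis(benzyloxy)phenyl]ethyl}phenoxy)benzene, 14 3-iodoanisole, 15 trimethylsilylacetylene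
Product: 18 1-(benzyloxy)-2-(4-{2-[2,5-bis(benzyloxy)phenyl]ethyl}phenoxy)-4-[(3-methoxyphenyl)ethynyl]benzene, via silylated arylalkyne 16 (not isolated), via 3-ethynylanisole 17 (not isolated)
Conditions: 14 and 15 (1.3 equiv each), PdCl2(PPh3)2 (5 mol%), CuI (10 mol%), Et3N, toluene, rt; then 13 (1.0 equiv), DBU, H2O (1.5 equiv), 80 °C
Reagents that add atoms: none
Why: Pd(0) inserts into the C–I bond of 14 at room temperature, the copper acetylide of 15 transmetalates and reductive elimination gives 16, whose C–Si bond is inert to dry triethylamine so that the alkyne cannot be arylated twice. DBU and water then cleave the C–Si bond to free 17, and at 80 °C its copper acetylide couples with 13 after oxidative addition of palladium into the C–Br bond. The closest known reaction type is the one-pot sila-Sonogashira synthesis of unsymmetrical diarylalkynes with in situ amidine/water desilylation. No ring is closed and no stereocentre is created. The selectivity required is the ordering of the two couplings, so that no symmetrical diarylalkyne forms; it is secured by the silyl cap, by adding 13 only after 14 is consumed, and by the C–I/C–Br reactivity gap, the bromide para to the benzyloxy group being inert at room temperature. The benzyl ethers, the diaryl ether and the methyl ether are spectators, and the inductively withdrawing meta-aryloxy group assists oxidative addition into the otherwise electron-rich bromide.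

Step 11
Reactants: 18 1-(benzyloxy)-2-(4-{2-[2,5-bis(benzyloxy)phenyl]ethyl}phenoxy)-4-[(3-methoxyphenyl)ethynyl]benzene
Product: 19 2-[2-(4-{2-hydroxy-5-[2-(3-methoxyphenyl)ethyl]phenoxy}phenyl)ethyl]benzene-1,4-diol
Conditions: H2 (1 atm), 10% Pd/C, EtOAc/MeOH, rt; filtration and concentration under argon
Reagents that add atoms: none
Why: Heterogeneous catalytic hydrogenation saturates the diarylalkyne to the ethylene bridge and hydrogenolyses the three benzylic C–O bonds in one operation, while the aryl methyl ether, the diaryl ether and the arenes are inert at 1 atm and room temperature.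

**Compound list**
1 | 5-bromosalicylaldehyde | O=Cc1cc(Br)ccc1O | starting material
2 | 2-(benzyloxy)-5-bromobenzaldehyde | O=Cc1cc(Br)ccc1OCc1ccccc1 | intermediate
3 | 2-(benzyloxy)-5-bromophenyl formate | O=COc1cc(Br)ccc1OCc1ccccc1 | intermediate (not isolated)
4 | 2-(benzyloxy)-5-bromophenol | Oc1cc(Br)ccc1OCc1ccccc1 | intermediate
5 | 4-fluorobenzaldehyde | O=Cc1ccc(F)cc1 | starting material
6 | 4-[2-(benzyloxy)-5-bromophenoxy]benzaldehyde | O=Cc1ccc(Oc2cc(Br)ccc2OCc2ccccc2)cc1 | intermediate
7 | 2,5-dihydroxybenzaldehyde | O=Cc1cc(O)ccc1O | starting material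
8 | 2,5-bis(benzyloxy)benzaldehyde | O=Cc1cc(OCc2ccccc2)ccc1OCc1ccccc1 | intermediate
9 | [2,5-bis(benzyloxy)phenyl]methanol | OCc1cc(OCc2ccccc2)ccc1OCc1ccccc1 | intermediate
10 | 1,4-bis(benzyloxy)-2-(bromomethyl)benzene | BrCc1cc(OCc2ccccc2)ccc1OCc1ccccc1 | intermediate
11 | diethyl {[2,5-bis(benzyloxy)phenyl]methyl}phosphonate | CCOP(=O)(Cc1cc(OCc2ccccc2)ccc1OCc1ccccc1)OCC | intermediate
12 | 1-(benzyloxy)-4-bromo-2-(4-{(E)-2-[2,5-bis(benzyloxy)phenyl]ethenyl}phenoxy)benzene | Brc1ccc(OCc2ccccc2)c(Oc2ccc(/C=C/c3cc(OCc4ccccc4)ccc3OCc3ccccc3)cc2)c1 | intermediate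
13 | 1-(benzyloxy)-4-bromo-2-(4-{2-[2,5-bis(benzyloxy)phenyl]ethyl}phenoxy)benzene | Brc1ccc(OCc2ccccc2)c(Oc2ccc(CCc3cc(OCc4ccccc4)ccc3OCc3ccccc3)cc2)c1 | intermediate
14 | 3-iodoanisole | COc1cccc(I)c1 | starting material
15 | trimethylsilylacetylene | C#C[Si](C)(C)C | starting material
16 | [(3-methoxyphenyl)ethynyl]trimethylsilane | COc1cccc(C#C[Si](C)(C)C)c1 | intermediate (not isolated)
17 | 1-ethynyl-3-methoxybenzene (3-ethynylanisole) | COc1cccc(C#C)c1 | intermediate (not isolated)
18 | 1-(benzyloxy)-2-(4-{2-[2,5-bis(benzyloxy)phenyl]ethyl}phenoxy)-4-[(3-methoxyphenyl)ethynyl]benzene | COc1cccc(C#Cc2ccc(OCc3ccccc3)c(Oc3ccc(CCc4cc(OCc5ccccc5)ccc4OCc4ccccc4)cc3)c2)c1 | intermediate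
19 | 2-[2-(4-{2-hydroxy-5-[2-(3-methoxyphenyl)ethyl]phenoxy}phenyl)ethyl]benzene-1,4-diol | COc1cccc(CCc2ccc(O)c(Oc3ccc(CCc4cc(O)ccc4O)cc3)c2)c1 | target

**Step count**
Total steps: 11.
Longest linear sequence: 8 steps (steps 4, 5, 6, 7, 8, 9, 10, 11, from 2,5-dihydroxybenzaldehyde). The ring B/C branch (steps 1–3) joins at step 8.

**Steps most likely to fail**

Step 10. Oxidative addition into the electron-rich C–Br bond of 13 may be slow at 80 °C. The freed alkyne 17 would then be consumed by copper-mediated oxidative homocoupling, or the catalyst would decay before the second coupling is complete. The fallback sets out from 13 and replaces the leaving group and the one-pot format. An aromatic Finkelstein exchange (NaI, CuI cat., trans-N,N'-dimethylcyclohexane-1,2-diamine, dioxane, 110 °C) should give 1-(benzyloxy)-2-(4-{2-[2,5-bis(benzyloxy)phenyl]ethyl}phenoxy)-4-iodobenzene F1. This is then coupled at room temperature (PdCl2(PPh3)2, CuI, Et3N, THF) with 17 that has been made and isolated separately from 14 and 15 through 16 (Sonogashira coupling, then K2CO3/MeOH). The sequence comes back to the route at 18.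

Step 9. Diimide may disproportionate faster than it transfers hydrogen to the conjugated 1,2-diarylethene, so the reduction could stall and leave alkene that is hard to separate from 13. The fallback sets out from 12 and omits the separate saturation. Compound 12 is taken as such through the one-pot coupling of step 10 with 14 and 15 to give 1-(benzyloxy)-2-(4-{(E)-2-[2,5-bis(benzyloxy)phenyl]ethenyl}phenoxy)-4-[(3-methoxyphenyl)ethynyl]benzene F2; the 1,2-disubstituted stilbene is a poor Heck acceptor. Hydrogenation under the conditions of step 11 then saturates alkyne and alkene together and removes the benzyl groups, coming back to the route at 19.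

Step 11. Hydrogenolysis may stall at partly benzylated stages through catalyst poisoning by copper, iodide or amine residues carried over from step 10, and the freed hydroquinone ring may oxidise in air to the quinone during work-up. The fallback sets out from 18 and separates reduction from deprotection. Hydrogenation over Pd/C attenuated with diphenyl sulfide should saturate only the alkyne and give 1-(benzyloxy)-2-(4-{2-[2,5-bis(benzyloxy)phenyl]ethyl}phenoxy)-4-[2-(3-methoxyphenyl)ethyl]benzene F3. The benzyl ethers are then cleaved non-reductively with BCl3 and pentamethylbenzene in CH2Cl2 at −78 °C, conditions that spare the aryl methyl ether, followed by a methanol quench and a work-up with aqueous sodium dithionite. This comes back to the route at 19.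

**Further compounds**
F1 | step 10 | 1-(benzyloxy)-2-(4-{2-[2,5-bis(benzyloxy)phenyl]ethyl}phenoxy)-4-iodobenzene | Ic1ccc(OCc2ccccc2)c(Oc2ccc(CCc3cc(OCc4ccccc4)ccc3OCc3ccccc3)cc2)c1
F2 | step 9 | 1-(benzyloxy)-2-(4-{(E)-2-[2,5-bis(benzyloxy)phenyl]ethenyl}phenoxy)-4-[(3-methoxyphenyl)ethynyl]benzene | COc1cccc(C#Cc2ccc(OCc3ccccc3)c(Oc3ccc(/C=C/c4cc(OCc5ccccc5)ccc4OCc4ccccc4)cc3)c2)c1
F3 | step 11 | 1-(benzyloxy)-2-(4-{2-[2,5-bis(benzyloxy)phenyl]ethyl}phenoxy)-4-[2-(3-methoxyphenyl)ethyl]benzene | COc1cccc(CCc2ccc(OCc3ccccc3)c(Oc3ccc(CCc4cc(OCc5ccccc5)ccc4OCc4ccccc4)cc3)c2)c1
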